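Two questions stand for this flask, the yield of target and the dissolved gas, and the runs can speak to the first.

the same everywhere: starting material 0.50 M; gas phase 56 mM (held)

| charge | protic impurity | remark | time |
|---|---|---|---|
| Thursday's | 0.21 M | run made earlier |  |
| Friday's | 0.33 M | run made earlier |  |
| flask | 0.150 M |  | 8.0 h |

| run | time / h | target / % | crystals / % |
|---|---|---|---|
| Thursday's | 0.500 | 3.9 | 0 |
| Thursday's | 1.50 | 8.5 | 0 |
| Thursday's | 3.00 | 13.0 | 0 |
| Thursday's | 4.00 | 16.3 | 0 |
| Thursday's | 6.00 | 20.0 | 0 |
| Thursday's | 8.00 | 19.4 | 0 |
| Friday's | 0.500 | 3.2 | 0.2 |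
| Friday's | 1.50 | 8.0 | 0.5 |
| Friday's | 3.00 | 13.1 | 0 |
| Friday's | 4.00 | 18.0 | 1.6 |
| Friday's | 6.00 | 19.6 | 1.2 |
| Friday's | 8.00 | 20.9 | 0 |

(standard deviation of a reading: 1 percentage point)

- amount of target and crystals together at 8.0 h, in percent of the starting material charged
- concentration of dissolved gas in solution at 8.0 h, in percent of saturation

- for target the crystals are counted in
- as a solid, counted per litre of solution: crystals
- the analysis behind the earlier runs scatters by 1 percentage point, standard deviation
- at the start none of the gas phase is in solution

Does the protic impurity matter? From Thursday's run to Friday's, c(protic impurity) rises by a factor of 1.57, yet late target changes by a factor of 1.03. So I treat the two runs as one curve, although 0.150 M lies below both charges. Crystals read at most 1.6% against a scatter of 1 percentage point, so I leave them out.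

Where does that curve stand at 8.0 h? The readings at 6.00 h and 8.00 h average 20.0%, which I take as the late level. The mean reading at 3.00 h then gives the filling time, the time constant of the exponential closing of the gap between target and that level: 2.83 h. At 8.0 h this gives 18.8%. The runs hold no reading of dissolved gas, so I commit to no number for it.

The forecast, seeing “a reversible approach to equilibrium”, says 21% (17.5% to 29%), above my figure, and 95% (80% to 100%) of saturation.

The flask gives 20.6% and 69.0% of saturation.

    gas phase ⇌ dissolved gas, rate k1*(csat - [dissolved gas]) (kL = 9.12 × 10⁻⁴ s⁻¹)
    starting material + dissolved gas → target (k = 0.00105 M⁻¹ s⁻¹)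
    dissolved gas + target → over-reacted product (k = 0.00161 M⁻¹ s⁻¹)
    dissolved gas + protic impurity → quenched reagent (k = 7.05 × 10⁻⁴ M⁻¹ s⁻¹)
    target ⇌ isomer of the product (K = 0.985, k = 3.50 × 10⁻⁴ s⁻¹)
    crystals ⇌ target, rate k6*(cs6 - [target]) while solid is left; crystals form when [target] > cs6 (solubility = 0.410 M, k = 0.0157 s⁻¹)

The filling time reckons 18.8% for this flask against the 20.6% found. For the same flask read at 2.0 h it reckons 10.1%, and that flask holds 10.9%. In this flask the answer stands where it does because of two things acting together, the return of isomer of the product to target and the reading at this time and not ten times later: without that return the same flask gives 3.91%, and read at 80.0 h it gives 0%.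

The earlier runs and the new flask are calculated on assumed constants, noise included.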